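**Plan**
Retrosynthesis: the pyran ring is cut first at C4–C4a and O1–C2 (3-methylbut-2-enal plus a 2',4',5'-trihydroxy-6'-methoxydihydrochalcone), then the C8–O bond (the oxygen para to the chelated phenol), then the Cα–Cβ bond of the propanone chain (acetophenone plus benzaldehyde).
Forward: the chain is joined by Claisen–Schmidt condensation, the enone C=C is hydrogenated, the fourth ring oxygen is introduced by para-hydroxylation, and the pyran ring is closed last on the unprotected triol.
Enabling feature: in the triol, C4a is the only hydrogen-bearing carbon of the benzene ring and lies between the oxygens on C5 and C8a (the 2-position of a resorcinol); the C5 hydroxyl is hydrogen-bonded to the C6 ketone, which leaves the C8a oxygen to close the ring.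
Stereochemistry: the target has no stereocenter; the C3=C4 alkene is cis by ring constraint and the E geometry of the chalcone is erased by hydrogenation.
No protecting group is used; the sulfate ester formed during the hydroxylation guards the new oxygen until it is hydrolysed.

Key step: step 4

Assumption: the target is achiral, so no configuration has to be set; compounds 1, 2 and 7 are taken as purchased.

**Step 1**
Reactants: 1 1-(2,4-dihydroxy-6-methoxyphenyl)ethan-1-one; 2 benzaldehyde
Product: 3 (E)-1-(2,4-dihydroxy-6-methoxyphenyl)-3-phenylprop-2-en-1-one
Conditions: KOH (50% aq, large excess), EtOH, rt, 48–72 h; then cold dilute HCl to pH 4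
Reagents that add atoms: none
Why: Claisen–Schmidt (crossed aldol) condensation, in which the methyl ketone enolate adds to non-enolizable benzaldehyde and E1cB loss of water should give the conjugated E-enone while the phenols are masked in the flask as their potassium phenoxides.

**Step 2**
Reactants: 3 (E)-1-(2,4-dihydroxy-6-methoxyphenyl)-3-phenylprop-2-en-1-one
Product: 4 1-(2,4-dihydroxy-6-methoxyphenyl)-3-phenylpropan-1-one
Conditions: H2 (1 atm), 10% Pd/C, EtOAc, rt, stopped after uptake of one equivalent
Reagents that add atoms: none
Why: Heterogeneous catalytic hydrogenation should saturate the conjugated C=C well before the hydrogen-bonded, electron-rich aryl ketone is touched, the standard chalcone-to-dihydrochalcone reduction; no stereocenter arises.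

**Step 3**
Reactants: 4 1-(2,4-dihydroxy-6-methoxyphenyl)-3-phenylpropan-1-one
Product: 6 1-(2,4,5-trihydroxy-6-methoxyphenyl)-3-phenylpropan-1-one, via aryl potassium sulfate 5 (not isolated)
Conditions: K2S2O8 (1.1 equiv), 2 M aq KOH, 10 °C → rt, 24 h; HCl to pH 4, Et2O wash to recover 4; aqueous phase made 2 M in HCl, 90 °C, 30 min, Ar
Reagents that add atoms: potassium peroxodisulfate, [K+].[K+].[O-]S(=O)(=O)OOS(=O)(=O)[O-]
Why: Elbs persulfate oxidation, in which the phenoxide of the C2' hydroxyl attacks the peroxide oxygen through its para carbon C5' (the only free position para to a phenolic oxygen, and also ortho to the C4' phenoxide), the sulfate ester 5 shields the new oxygen from further oxidation until acid hydrolysis, and the close model is the known para-hydroxylation of 2-hydroxy-4,6-dimethoxyacetophenone.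

**Step 4**
Reactants: 6 1-(2,4,5-trihydroxy-6-methoxyphenyl)-3-phenylpropan-1-one; 7 3-methylbut-2-enal
Product: 10 flemistrictin D, via benzylic carbinol 8 (not isolated), via ortho-quinone methide 9 (not isolated)
Conditions: 7 (2 equiv), degassed pyridine, 120 °C, sealed tube, Ar, 12 h
Reagents that add atoms: none
Why: In hot pyridine the carbon of 6 between the C2' and C4' hydroxyls (the only unsubstituted ring carbon, the future C4a) should add to the aldehyde carbon of 7 in an aldol-type C-alkylation of the phenoxide to give carbinol 8, which loses water to the (Z)-vinyl ortho-quinone methide 9; thermal disrotatory oxa-6π electrocyclization of the O=C–C=C–C=C unit of 9 then joins the quinone-methide oxygen to the dimethyl-bearing carbon and restores the arene. The closest known reaction is the pyridine- or amine-mediated chromenylation of resorcinols with α,β-unsaturated aldehydes (formal [3+3] annulation by condensation and electrocyclization), which turns 2,4-dihydroxyacetophenone into 6-acetyl-5-hydroxy-2,2-dimethylchromene. The one ring that closes is the six-membered 2H-pyran, and it closes by a pericyclic six-electron process, not by an ionic addition. No stereocenter is created, since the new sp3 carbon carries two methyl groups and the ring alkene can only be cis. The step needs selectivity between the two phenolic oxygens that flank the new C–C bond: the C2' hydroxyl is locked in a hydrogen bond to the ketone and is the less acidic one, so water should be lost through, and the ring should close onto, the C4' oxygen para to the ketone, while the C5' hydroxyl is not ortho to the reacting carbon and the occupied C5' position excludes any isomeric C–C bond.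

**Compound list**
1 | 1-(2,4-dihydroxy-6-methoxyphenyl)ethan-1-one (2',4'-dihydroxy-6'-methoxyacetophenone) | CC(=O)c1c(O)cc(O)cc1OC | starting material
2 | benzaldehyde | O=Cc1ccccc1 | starting material
3 | (E)-1-(2,4-dihydroxy-6-methoxyphenyl)-3-phenylprop-2-en-1-one (chalcone, E alkene) | COc1cc(O)cc(O)c1C(=O)/C=C/c1ccccc1 | intermediate
4 | 1-(2,4-dihydroxy-6-methoxyphenyl)-3-phenylpropan-1-one (dihydrochalcone) | COc1cc(O)cc(O)c1C(=O)CCc1ccccc1 | intermediate
5 | potassium [2,4-dihydroxy-6-methoxy-5-(3-phenylpropanoyl)phenyl] sulfate (not isolated) | COc1c(OS(=O)(=O)[O-])c(O)cc(O)c1C(=O)CCc1ccccc1.[K+] | intermediate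
6 | 1-(2,4,5-trihydroxy-6-methoxyphenyl)-3-phenylpropan-1-one | COc1c(O)c(O)cc(O)c1C(=O)CCc1ccccc1 | intermediate
7 | 3-methylbut-2-enal | CC(C)=CC=O | starting material
8 | 1-[2,4,5-trihydroxy-3-(1-hydroxy-3-methylbut-2-en-1-yl)-6-methoxyphenyl]-3-phenylpropan-1-one (racemic carbinol, not isolated) | COc1c(O)c(O)c(C(O)C=C(C)C)c(O)c1C(=O)CCc1ccccc1 | intermediate
9 | (6Z)-2,5-dihydroxy-3-methoxy-6-(3-methylbut-2-en-1-ylidene)-4-(3-phenylpropanoyl)cyclohexa-2,4-dien-1-one (ortho-quinone methide, not isolated) | COC1=C(O)C(=O)/C(=C\C=C(C)C)C(O)=C1C(=O)CCc1ccccc1 | intermediate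
10 | flemistrictin D, 1-(5,8-dihydroxy-7-methoxy-2,2-dimethyl-2H-chromen-6-yl)-3-phenylpropan-1-one (no stereocenter) | COc1c(O)c2c(c(O)c1C(=O)CCc1ccccc1)C=CC(C)(C)O2 | target

**Totals**
Total step count: 4. Longest linear sequence: 4 steps (1 → 3 → 4 → 6 → 10).

**Steps most likely to fail, with fallbacks**

Step 3. The electron-rich resorcinol dianion may be over-oxidized by radical pathways, or conversion may stall, so that little of the para-sulfate forms. The fallback sets out from 4 and replaces persulfate by a Teuber oxidation: ON(SO3K)2 in acetone/water buffered with KH2PO4 at rt should oxidize 4 at the carbon para to the C2' hydroxyl to the hydroxy-para-quinone 2-hydroxy-6-methoxy-5-(3-phenylpropanoyl)cyclohexa-2,5-diene-1,4-dione F1. Reduction of this quinone with Na2S2O4 in EtOAc/water at rt under Ar should give the triol, and the route is rejoined at 6.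

Step 4. The pyran may close onto the chelated C2' oxygen to give the angular isomer, or the hydroxyhydroquinone may be oxidized by traces of air in hot base. The fallback sets out from 6 and moves the annulation one oxidation level up. Ag2O in EtOAc at rt should convert 6 into 2-hydroxy-6-methoxy-5-(3-phenylpropanoyl)cyclohexa-2,5-diene-1,4-dione F1, a vinylogous acid whose only nucleophilic carbon is the future C4a. Condensation of this hydroxyquinone with 7 in pyridine at 80 °C (Knoevenagel condensation and oxa-6π electrocyclization, as known for 2-hydroxy-1,4-naphthoquinone with the same aldehyde) should give 7-methoxy-2,2-dimethyl-6-(3-phenylpropanoyl)-2H-chromene-5,8-dione F2, the para-quinone being favoured over the ortho-quinone isomer under the reversible closure. Reduction with Na2S2O4 in EtOAc/water under Ar should then give the hydroquinone, and the route is rejoined at 10.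

Step 1. Enolization of the doubly deprotonated ketone may be slow, and the 2'-hydroxychalcone may cyclize to the flavanone on work-up. The fallback sets out from 1 and masks both phenols first: BnBr and K2CO3 in DMF at 80 °C should give 1-[2,4-bis(benzyloxy)-6-methoxyphenyl]ethan-1-one F3. Claisen–Schmidt condensation of this ketone with 2 (KOH, EtOH, rt) should give (E)-1-[2,4-bis(benzyloxy)-6-methoxyphenyl]-3-phenylprop-2-en-1-one F4, which cannot form a flavanone. Hydrogenation over Pd/C (H2, 1 atm, EtOAc/MeOH, rt) should saturate the alkene and remove both benzyl groups in one operation, and the route is rejoined at 4, so that steps 1 and 2 are both replaced.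

**Further compounds**
F1 | step 3 | 2-hydroxy-6-methoxy-5-(3-phenylpropanoyl)cyclohexa-2,5-diene-1,4-dione | COC1=C(C(=O)CCc2ccccc2)C(=O)C=C(O)C1=O
F2 | step 4 | 7-methoxy-2,2-dimethyl-6-(3-phenylpropanoyl)-2H-chromene-5,8-dione | COC1=C(C(=O)CCc2ccccc2)C(=O)C2=C(OC(C)(C)C=C2)C1=O
F3 | step 1 | 1-[2,4-bis(benzyloxy)-6-methoxyphenyl]ethan-1-one | CC(=O)c1c(OC)cc(OCc2ccccc2)cc1OCc1ccccc1
F4 | step 1 | (E)-1-[2,4-bis(benzyloxy)-6-methoxyphenyl]-3-phenylprop-2-en-1-one | COc1cc(OCc2ccccc2)cc(OCc2ccccc2)c1C(=O)/C=C/c1ccccc1
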